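**Plan**

- Cuts: (i) both C–C bonds of the methylene bridge, giving ring A monomer 16, ring B monomer 12 and a CH2 iminium unit. (ii) In ring B (C1 = ring C=O between the butanoyl carbon C2 and the bridge carbon C6; C4 = quaternary carbon) the bonds C1–C6 and C2–C3, leaving keto ester 5 (C3–C6) and ethoxyethynyl ketone 9 (C1, C2 and the butanoyl group).
- Enabling feature: ring B is a cyclic 2-acyl-1,3,5-triketone, the blocked tautomer of an acylphloroglucinol. Its ring carbons alternate acceptor (C1, C3, C5) and donor (C2, C6) character, and the quaternary C4 lies between two carbonyl carbons. C3–C6 can therefore be carried as a non-enolisable α,α-disubstituted β-keto ester, and C1–C2 delivered as a butanoylketene equivalent in an anionic (4+2) annulation.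
- Forward order: 1 → 5 (two dianion alkylations, oxidation); 6 + 7 → 9; 5 + 9 → ring B (step 6); enol ether hydrolysis → 12; phloroglucinol → ring A monomer 16; a Mannich-type methylene transfer joins 12 and 16.
- Stereochemistry: the only stereocentre (C4 of ring B) is set acyclically in step 2 by 1,2-induction from the carbinol of methyl (R)-3-hydroxybutanoate, which is then oxidised to the C5 carbonyl. C4 bears no hydrogen and no later step breaks a bond to it.

Key step: step 6

Remark: enolised triketones and their ethers are written as single tautomers; the CIP descriptors quoted refer to the tautomer drawn, the spatial arrangement at the quaternary carbon being the same throughout.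

**Route**

Step 1
Reactants: 1 methyl (R)-3-hydroxybutanoate
Product: 2 methyl (2R,3R)-3-hydroxy-2-methylbutanoate
Conditions: LiN(iPr)2 (2.2 equiv), THF, −78 → −20 °C; MeI, DMPU, −78 → 0 °C
Reagents that add atoms: iodomethane, CI
Why: Fráter–Seebach alkylation, in which the chelated lithium alkoxide–enolate is methylated anti to the C3 oxygen without hydroxyl protection; the new C2 centre is of no consequence because it is planarised again in step 2.

Step 2
Reactants: 2 methyl (2R,3R)-3-hydroxy-2-methylbutanoate; 3 1-bromo-3-methylbut-2-ene (prenyl bromide)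
Product: 4 methyl (2R)-2-[(1R)-1-hydroxyethyl]-2,5-dimethylhex-4-enoate
Conditions: LiN(iPr)2 (2.3 equiv), THF, −78 → −10 °C; 3 (1.5 equiv), DMPU, −78 → 0 °C
Reagents that add atoms: none
Why: Second Fráter–Seebach alkylation, in which prenyl bromide (SN2 at its primary carbon) attacks the face of the chelated tetrasubstituted enolate opposite to the C3 methyl group, so the quaternary centre should be set as (R) by 1,2-induction from the (R)-carbinol.

Step 3
Reactants: 4 methyl (2R)-2-[(1R)-1-hydroxyethyl]-2,5-dimethylhex-4-enoate
Product: 5 methyl (2R)-2-acetyl-2,5-dimethylhex-4-enoate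
Conditions: Dess–Martin periodinane (1.3 equiv), CH2Cl2, 0 → 23 °C
Reagents that add atoms: none
Why: Dess–Martin oxidation turns the carbinol that steered step 2 into the ketone carbonyl, and the neighbouring quaternary centre, having no α-hydrogen, cannot epimerise.

Step 4
Reactants: 6 ethoxyethyne (ethoxyacetylene); 7 butanal
Product: 8 1-ethoxyhex-1-yn-3-ol (racemic)
Conditions: n-BuLi (1.05 equiv), THF, −78 °C; then 7, −78 → −20 °C
Reagents that add atoms: none
Why: Standard 1,2-addition of a lithium alkoxyacetylide to an aldehyde; the racemic carbinol centre is removed in step 5.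

Step 5
Reactants: 8 1-ethoxyhex-1-yn-3-ol
Product: 9 1-ethoxyhex-1-yn-3-one
Conditions: MnO2 (activated, 15 equiv), CH2Cl2, 23 °C
Reagents that add atoms: none
Why: MnO2 oxidation of a propargylic alcohol under neutral conditions, which avoids the acid-triggered Meyer–Schuster rearrangement of the ynol ether.

Step 6
Reactants: 5 methyl (2R)-2-acetyl-2,5-dimethylhex-4-enoate; 9 1-ethoxyhex-1-yn-3-one
Product: 11 (6R)-2-butanoyl-3-ethoxy-5-hydroxy-6-methyl-6-(3-methylbut-2-en-1-yl)cyclohexa-2,4-dien-1-one, via Michael adduct 10 (not isolated)
Conditions: LiN(SiMe3)2 (1.1 equiv), THF, −78 °C; 9 (1.1 equiv), −78 → 23 °C, then 45 °C; 1 M HCl to pH 3, 0 °C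
Reagents that add atoms: none
Why: The lithium enolate of the acetyl group of 5 adds to the ethoxy-bearing alkyne carbon of 9, a butanoylketene equivalent with no acidic hydrogen between its two acceptor carbons, whose ynol-ether polarisation makes that carbon the acyl-like electrophile, and the allenolate formed relays a proton to give the extended dienolate of 10. The α-carbon of this dienolate (the CH between the enol-ether carbon and the butanoyl carbonyl) then attacks the methyl ester in a Dieckmann condensation, a 6-(enolexo)-exo-trig closure, and loss of methoxide gives the enolate of acyl dione 11, whose acidity consumes the methoxide and makes the cascade irreversible. The closest known reaction type is the consecutive Michael–Claisen (Michael–Dieckmann) annulation of ketone enolates with alkynones and alkynoates that gives cyclohexane-1,3-diones and resorcinols. No stereocentre is formed: the quaternary carbon set in step 2 lies between the ketone and the ester, carries no hydrogen and is touched by neither bond formation, so its configuration should pass unchanged into the ring. The step needs conjugate instead of carbonyl addition and ring closure through carbon; the substrate secures both, because the carbonyl of 9 is deactivated as an alkynylogous ester while aldol addition is reversible, the only enolisable position of 5 is its acetyl methyl, and of the nucleophilic sites of the dienolate only that α-carbon can reach the ester through a six-membered transition state.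

Step 7
Reactants: 11 (6R)-2-butanoyl-3-ethoxy-5-hydroxy-6-methyl-6-(3-methylbut-2-en-1-yl)cyclohexa-2,4-dien-1-one
Product: 12 (4R)-2-butanoyl-3,5-dihydroxy-4-methyl-4-(3-methylbut-2-en-1-yl)cyclohexa-2,5-dien-1-one
Conditions: 1 M HCl, THF, 23 °C
Reagents that add atoms: water, O
Why: Acid-catalysed hydrolysis of a vinylogous ester by addition of water to the enol-ether carbon and loss of ethanol, fast here because that carbon is β to two carbonyl groups and mild enough to leave the prenyl double bond and the quaternary centre untouched.

Step 8
Reactants: 13 phloroglucinol (benzene-1,3,5-triol); 14 hexanoyl chloride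
Product: 15 1-(2,4,6-trihydroxyphenyl)hexan-1-one
Conditions: AlCl3 (3.5 equiv), PhNO2–CH2Cl2, 0 → 45 °C
Reagents that add atoms: none
Why: Friedel–Crafts acylation of the symmetrical, highly activated arene, in which the first acyl group (a chelated ortho-hydroxy ketone) deactivates the ring against a second acylation.

Step 9
Reactants: 15 1-(2,4,6-trihydroxyphenyl)hexan-1-one
Product: 16 1-(2,6-dihydroxy-4-methoxyphenyl)hexan-1-one
Conditions: Me2SO4 (1.0 equiv), K2CO3 (1.0 equiv), acetone, 23 °C
Reagents that add atoms: dimethyl sulfate, COS(=O)(=O)OC
Why: Williamson-type O-methylation, selective because the two hydroxyls ortho to the ketone are held in hydrogen bonds to the carbonyl, so one equivalent of Me2SO4 should methylate the more acidic, free para-hydroxyl.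

Step 10
Reactants: 12 (4R)-2-butanoyl-3,5-dihydroxy-4-methyl-4-(3-methylbut-2-en-1-yl)cyclohexa-2,5-dien-1-one; 16 1-(2,6-dihydroxy-4-methoxyphenyl)hexan-1-one
Product: 19 elaphopilosin B, via Mannich base 17 (not isolated), via methylene trione 18 (not isolated)
Conditions: CH2=NMe2+ I− (1.0 equiv), NaOAc (1.1 equiv), MeCN, 0 → 23 °C; then 16 (3 equiv), 40 °C
Reagents that add atoms: N,N-dimethylmethyleneiminium iodide (Eschenmoser's salt), C=[N+](C)C.[I-]
Why: Mannich reaction at the only ring CH of 12 gives zwitterion 17, which loses dimethylamine by retro-Michael elimination to the 2-methylene trione 18 (an ortho-quinone-methide analogue) that the excess acylphloroglucinol 16 should capture at either of its two equivalent free ring positions in a Friedel–Crafts-type Michael addition, the quaternary centre not being involved.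

**Compound list**

1 | methyl (R)-3-hydroxybutanoate | C[C@@H](O)CC(=O)OC | starting material
2 | methyl (2R,3R)-3-hydroxy-2-methylbutanoate | C[C@@H](O)[C@@H](C)C(=O)OC | intermediate
3 | 1-bromo-3-methylbut-2-ene (prenyl bromide) | CC(C)=CCBr | starting material
4 | methyl (2R)-2-[(1R)-1-hydroxyethyl]-2,5-dimethylhex-4-enoate | C[C@@H](O)[C@@](C)(CC=C(C)C)C(=O)OC | intermediate
5 | methyl (2R)-2-acetyl-2,5-dimethylhex-4-enoate | CC(=O)[C@@](C)(CC=C(C)C)C(=O)OC | intermediate
6 | ethoxyethyne (ethoxyacetylene) | C#COCC | starting material
7 | butanal | CCCC=O | starting material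
8 | 1-ethoxyhex-1-yn-3-ol (racemic) | CCCC(O)C#COCC | intermediate
9 | 1-ethoxyhex-1-yn-3-one | CCCC(=O)C#COCC | intermediate
10 | methyl (2R)-2-(3-ethoxy-5-oxooct-3-enoyl)-2,5-dimethylhex-4-enoate (Michael adduct, alkene isomers, not isolated) | CCCC(=O)C=C(OCC)CC(=O)[C@@](C)(CC=C(C)C)C(=O)OC | intermediate
11 | (6R)-2-butanoyl-3-ethoxy-5-hydroxy-6-methyl-6-(3-methylbut-2-en-1-yl)cyclohexa-2,4-dien-1-one | CCCC(=O)C1=C(OCC)C=C(O)[C@@](C)(CC=C(C)C)C1=O | intermediate
12 | (4R)-2-butanoyl-3,5-dihydroxy-4-methyl-4-(3-methylbut-2-en-1-yl)cyclohexa-2,5-dien-1-one | CCCC(=O)C1=C(O)[C@](C)(CC=C(C)C)C(O)=CC1=O | intermediate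
13 | phloroglucinol (benzene-1,3,5-triol) | Oc1cc(O)cc(O)c1 | starting material
14 | hexanoyl chloride | CCCCCC(=O)Cl | starting material
15 | 1-(2,4,6-trihydroxyphenyl)hexan-1-one | CCCCCC(=O)c1c(O)cc(O)cc1O | intermediate
16 | 1-(2,6-dihydroxy-4-methoxyphenyl)hexan-1-one | CCCCCC(=O)c1c(O)cc(OC)cc1O | intermediate
17 | (4R)-2-butanoyl-6-[(dimethylamino)methyl]-3,5-dihydroxy-4-methyl-4-(3-methylbut-2-en-1-yl)cyclohexa-2,5-dien-1-one (Mannich base, not isolated) | CCCC(=O)C1=C(O)[C@](C)(CC=C(C)C)C(O)=C(CN(C)C)C1=O | intermediate
18 | (4R)-2-(1-hydroxybutylidene)-4-methyl-6-methylidene-4-(3-methylbut-2-en-1-yl)cyclohexane-1,3,5-trione (methylene trione, not isolated) | CCCC(O)=C1C(=O)[C@](C)(CC=C(C)C)C(=O)C(=C)C1=O | intermediate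
19 | elaphopilosin B | CCCCCC(=O)c1c(O)cc(OC)c(CC2=C(O)[C@@](C)(CC=C(C)C)C(O)=C(C(=O)CCC)C2=O)c1O | target

**Step count and risks**

Total step count: 10. Longest linear sequence: 6 steps (1, 2, 3, 6, 7, 10).

Steps most likely to fail:

1. Step 6. The enolate may attack the ketone carbonyl of 9 or merely exchange a proton with its propyl side chain, an aldolate may lactonise onto the ester, or the open-chain adduct may not close in the same pot. Fallback, setting out from 5: the two bond formations are separated and the first is run under Lewis-acid control. Compound 5 is converted (LiN(SiMe3)2, Me3SiCl, THF, −78 °C) into its enol silane, methyl (2R)-2,5-dimethyl-2-[1-(trimethylsilyloxy)ethenyl]hex-4-enoate F1. This adds to 9 in a Mukaiyama–Michael reaction (TiCl4, CH2Cl2, −78 °C), in which only the oxocarbenium-like alkyne carbon of the activated ynone is attacked. The isolated adduct 10 is then closed by a separate Dieckmann condensation (NaH, THF, 0 → 40 °C), and the route is rejoined at 11.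

2. Step 10. Control may be lost in the three-component methylene transfer: double alkylation of 16, self-reaction or dimerisation of the transient methylene trione, or reversible re-addition of the amine. Fallback, setting out from 16: the one-carbon unit is placed on ring A first. One equivalent of N,N-dimethylmethyleneiminium iodide gives the benzylic Mannich base 1-[3-[(dimethylamino)methyl]-2,6-dihydroxy-4-methoxyphenyl]hexan-1-one F2, and MeI converts it into [3-hexanoyl-2,4-dihydroxy-6-methoxyphenyl]methyl-trimethylammonium iodide F3. With 12 and NaHCO3 in aqueous MeCN at 23 °C, F3 loses trimethylamine to an ortho-quinone methide that the enolate of 12 captures at its ring CH, returning to 19. Here the electrophile is released slowly in the presence of the only competent carbon nucleophile.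

3. Step 2. Enolisation of the hindered α-methyl alkoxide ester may be incomplete, O-alkylation may compete, or facial selectivity may erode when the quaternary centre is formed. Fallback, setting out from prenyl bromide 3 and commercial methyl 2-methyl-3-oxobutanoate: the centre is made by auxiliary-controlled alkylation of a preformed β-keto ester. Condensation with tert-butyl L-valinate gives the hydrogen-bonded enamino ester tert-butyl N-[(2Z)-4-methoxy-3-methyl-4-oxobut-2-en-2-yl]-L-valinate F4. Its lithio derivative (LiN(iPr)2, toluene, −78 °C) is alkylated by 3 to the imine tert-butyl N-[(3R)-3-(methoxycarbonyl)-3,6-dimethylhept-5-en-2-ylidene]-L-valinate F5. The donor additive (HMPA or THF) switches the facial sense of this alkylation, and the regime that gives the (R)-centre is used. Mild aqueous acid then releases the auxiliary and gives 5 directly, without the oxidation of step 3.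

**Further compounds**

F1 | step 6 | methyl (2R)-2,5-dimethyl-2-[1-(trimethylsilyloxy)ethenyl]hex-4-enoate | C=C(O[Si](C)(C)C)[C@@](C)(CC=C(C)C)C(=O)OC
F2 | step 10 | 1-[3-[(dimethylamino)methyl]-2,6-dihydroxy-4-methoxyphenyl]hexan-1-one | CCCCCC(=O)c1c(O)cc(OC)c(CN(C)C)c1O
F3 | step 10 | [3-hexanoyl-2,4-dihydroxy-6-methoxyphenyl]methyl-trimethylammonium iodide | CCCCCC(=O)c1c(O)cc(OC)c(C[N+](C)(C)C)c1O.[I-]
F4 | step 2 | tert-butyl N-[(2Z)-4-methoxy-3-methyl-4-oxobut-2-en-2-yl]-L-valinate | CC(C)[C@H](N/C(C)=C(C)\C(=O)OC)C(=O)OC(C)(C)C
F5 | step 2 | tert-butyl N-[(3R)-3-(methoxycarbonyl)-3,6-dimethylhept-5-en-2-ylidene]-L-valinate | CC(C)[C@H](N=C(C)[C@@](C)(CC=C(C)C)C(=O)OC)C(=O)OC(C)(C)C
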